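**Assumption:** (S)-citronellal is the commercial enantiomer needed. The alkylidene acceptor 3 is used as an E/Z mixture. The Ca–OH/enal lactol that can form in 16 is reversible.

## Retrosynthetic overview
1. The nine-membered ring is closed last by a macro Horner–Wadsworth–Emmons (HWE) olefination (C2=C3). The E-selective HWE puts the ester trans to C4, which is the ring-cis enal. The ester is then taken to the CHO, and Ca–OH is acetylated.
2. The E-trisubstituted C5=C6 alkene comes from cross-metathesis (CM) of a methallyl adduct with 4,4-dimethoxybutene. C8–OH comes from reagent-controlled Brown methallylation of an aldehyde.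
3. That aldehyde comes from one enamine Michael addition of (S)-citronellal, which already carries C10, to a phosphonoacetate-type acceptor. This sets C9 and C1 syn to each other.
4. Order of events: acyclic assembly (Michael, methallylation, CM), then ring closure, then redox and protecting-group clean-up. The ring stays acyclic until step 7, so there is no ring-strain problem before then.

## Route

**Step 1**
Reactants: 1 (2-(TBSO)acetaldehyde); 2 (tert-butyl diethylphosphonoacetate)
Product: 3 (tert-butyl 4-(TBSO)-2-(diethoxyphosphoryl)but-2-enoate, E/Z mixture)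
Conditions: TiCl4, N-methylmorpholine, THF, 0 °C → rt
Reagents that add atoms: none
Why: Knoevenagel condensation gives the doubly activated alkylidene acceptor; no stereocentre forms here, and the E/Z ratio is assumed not to matter because C1 is set by the catalyst in step 2.

**Step 2**
Reactants: 4 ((S)-citronellal); 3
Product: 5 (Michael adduct, aldehyde; C2 is an epimeric mixture)
Conditions: (S)-diphenylprolinol TMS ether (20 mol%), PhCO2H (20 mol%), toluene, 4 °C → rt
Reagents that add atoms: none
Why: Proposed new method: the (S)-Jørgensen–Hayashi catalyst forms the E-anti enamine of 4, which adds to the β-carbon of 3 through the Seebach synclinal transition state, with the phosphonate/ester-bearing carbon as the acceptor anchor; the closest known reaction is enamine Michael addition of aldehydes to nitroalkenes and alkylidene malonates, which gives syn adducts. This fixes C9 = R and C1 = S (target numbering) relative to the retained C10 = S, and the acidic C2–H is left epimeric and destroyed in step 7.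

**Step 3**
Reactants: 5; 6 (methallylmagnesium chloride)
Product: 7 (homoallylic alcohol, 8S)
Conditions: Ipc2BOMe (enantiomer chosen to give 8S) + 6, Et2O, –78 °C to give Ipc2B-methallyl; then 5, –78 °C; then NaBO3·4H2O, THF/H2O
Reagents that add atoms: 6, methallylmagnesium chloride, `C=C(C)C[Mg]Cl` (delivers the C4H7 unit)
Why: Brown asymmetric methallylation proceeds through a Zimmerman–Traxler chair and is reagent-controlled, so C8 (S) is set regardless of the α/β-branched substrate bias; the 1,1-disubstituted alkene is the handle for the CM in step 5.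

**Step 4**
Reactants: 7; 8 (TBSOTf)
Product: 9 (bis-TBS ether)
Conditions: 8, 2,6-lutidine, CH2Cl2, –78 °C
Reagents that add atoms: 8, TBSOTf, `CC(C)(C)[Si](C)(C)OS(=O)(=O)C(F)(F)F`
Why: Silylation of the hindered secondary alcohol prevents δ-lactonisation of the C8 alkoxide onto the C2′ ester and protects it for the later base, DIBAL and MnO2 steps; no stereocentre is touched.

**Step 5**
Reactants: 9; 10 (4,4-dimethoxybut-1-ene)
Product: 11 (E-trisubstituted alkene acetal)
Conditions: Hoveyda–Grubbs II (10 mol%), 10 (8 equiv), CH2Cl2, 40 °C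
Reagents that add atoms: none (10 is a reactant; ethylene is lost)
Why: Cross-metathesis of the 1,1-disubstituted methallyl alkene with a type-I terminal alkene is E-selective, placing C4 trans to C7 as required for the ring-trans C5=C6; the Ru carbene reacts preferentially at the methallyl alkene rather than the prenyl alkene.

**Step 6**
Reactants: 11
Product: 12 (β,γ-unsaturated aldehyde)
Conditions: PPTS, acetone/H2O (10:1), 50 °C
Reagents that add atoms: water, `O` (supplies the aldehyde O)
Why: Mild acetal hydrolysis; silyl ethers, tert-butyl ester and alkenes survive, and C9 cannot epimerise because C8 is no longer carbonyl.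

**Step 7**
Reactants: 12
Product: 13 (nine-membered-ring enoate)
Conditions: LiCl, DBU, MeCN, 2 mM, syringe-pump addition over 8 h, 25 °C
Reagents that add atoms: none
Why: Proposed new method: Masamune–Roush intramolecular HWE macrocyclisation, with the stabilised phosphonoacetate carbanion attacking the C3 aldehyde; the closest known reaction is macrocyclic HWE olefination of 12–16-membered rings, and high dilution is needed here. The E-selective elimination puts the ester trans to C4, giving the ring-cis C2=C3, and the preformed E-C5=C6 is retained.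

**Step 8**
Reactants: 13
Product: 14 (allylic alcohol)
Conditions: DIBAL-H (4 equiv), CH2Cl2, –78 → 0 °C
Reagents that add atoms: none (hydride only)
Why: DIBAL reduces the conjugated tert-butyl ester to the allylic alcohol while the silyl ethers and isolated alkenes survive; all stereocentres and alkene geometries are untouched.

**Step 9**
Reactants: 14
Product: 15 (enal, bis-TBS)
Conditions: MnO2 (20 equiv), CH2Cl2, rt
Reagents that add atoms: none
Why: MnO2 oxidises only the allylic primary alcohol, giving the ring-cis enal without epimerisation or alkene isomerisation.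

**Step 10**
Reactants: 15
Product: 16 (diol-enal)
Conditions: HF·pyridine, pyridine/THF, 0 °C → rt, 24 h
Reagents that add atoms: none
Why: Global Si–O cleavage by fluoride; the enal and the E/Z alkenes are stable to these buffered conditions.

**Step 11**
Reactants: 16; 17 (acetic anhydride)
Product: 18 (hydroxyacetyldictyolal)
Conditions: 17 (1.1 equiv), pyridine, DMAP (5 mol%), CH2Cl2, –20 °C
Reagents that add atoms: 17, acetic anhydride, `CC(=O)OC(C)=O`
Why: The unhindered primary Ca–OH is acetylated chemoselectively over the hindered, neopentyl-like secondary C8–OH, giving the target.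

## Compound list
1 | 2-[(tert-butyldimethylsilyl)oxy]acetaldehyde | `CC(C)(C)[Si](C)(C)OCC=O` | starting material
2 | tert-butyl 2-(diethoxyphosphoryl)acetate | `CC(C)(C)OC(=O)CP(=O)(OCC)OCC` | starting material
3 | tert-butyl 4-(TBSO)-2-(diethoxyphosphoryl)but-2-enoate (E/Z) | `CC(C)(C)OC(=O)C(=CCO[Si](C)(C)C(C)(C)C)P(=O)(OCC)OCC` | intermediate
4 | (3S)-3,7-dimethyloct-6-enal ((S)-citronellal) | `O=CC[C@@H](C)CCC=C(C)C` | starting material
5 | tert-butyl (3S,4R)-3-[(TBSO)methyl]-2-(diethoxyphosphoryl)-4-[(2S)-6-methylhept-5-en-2-yl]-5-oxopentanoate (C2 epimeric) | `O=C[C@H]([C@@H](C)CCC=C(C)C)[C@@H](CO[Si](C)(C)C(C)(C)C)C(C(=O)OC(C)(C)C)P(=O)(OCC)OCC` | intermediate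
6 | methallylmagnesium chloride | `C=C(C)C[Mg]Cl` | starting material
7 | tert-butyl (3S,4R,5S)-3-[(TBSO)methyl]-2-(diethoxyphosphoryl)-5-hydroxy-7-methyl-4-[(2S)-6-methylhept-5-en-2-yl]oct-7-enoate | `C=C(C)C[C@H](O)[C@H]([C@@H](C)CCC=C(C)C)[C@@H](CO[Si](C)(C)C(C)(C)C)C(C(=O)OC(C)(C)C)P(=O)(OCC)OCC` | intermediate
8 | tert-butyldimethylsilyl triflate | `CC(C)(C)[Si](C)(C)OS(=O)(=O)C(F)(F)F` | starting material
9 | 5-OTBS ether of 7 | `C=C(C)C[C@H](O[Si](C)(C)C(C)(C)C)[C@H]([C@@H](C)CCC=C(C)C)[C@@H](CO[Si](C)(C)C(C)(C)C)C(C(=O)OC(C)(C)C)P(=O)(OCC)OCC` | intermediate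
10 | 4,4-dimethoxybut-1-ene | `COC(OC)CC=C` | starting material
11 | tert-butyl (3S,4R,5S,7E)-5-(TBSO)-3-[(TBSO)methyl]-2-(diethoxyphosphoryl)-10,10-dimethoxy-7-methyl-4-[(2S)-6-methylhept-5-en-2-yl]dec-7-enoate | `COC(OC)C/C=C(\C)C[C@H](O[Si](C)(C)C(C)(C)C)[C@H]([C@@H](C)CCC=C(C)C)[C@@H](CO[Si](C)(C)C(C)(C)C)C(C(=O)OC(C)(C)C)P(=O)(OCC)OCC` | intermediate
12 | 10-oxo analogue of 11 (aldehyde) | `O=CC/C=C(\C)C[C@H](O[Si](C)(C)C(C)(C)C)[C@H]([C@@H](C)CCC=C(C)C)[C@@H](CO[Si](C)(C)C(C)(C)C)C(C(=O)OC(C)(C)C)P(=O)(OCC)OCC` | intermediate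
13 | tert-butyl (1E,4E,7S,8R,9R)-9-[(TBSO)methyl]-7-(TBSO)-5-methyl-8-[(2S)-6-methylhept-5-en-2-yl]cyclonona-1,4-diene-1-carboxylate | `CC(C)(C)[Si](C)(C)OC[C@H]1/C(C(=O)OC(C)(C)C)=C\C/C=C(\C)C[C@H](O[Si](C)(C)C(C)(C)C)[C@@H]1[C@@H](C)CCC=C(C)C` | intermediate
14 | {(1E,4E,7S,8R,9R)-9-[(TBSO)methyl]-7-(TBSO)-5-methyl-8-[(2S)-6-methylhept-5-en-2-yl]cyclonona-1,4-dien-1-yl}methanol | `CC(C)(C)[Si](C)(C)OC[C@H]1/C(CO)=C\C/C=C(\C)C[C@H](O[Si](C)(C)C(C)(C)C)[C@@H]1[C@@H](C)CCC=C(C)C` | intermediate
15 | (1E,4E,7S,8R,9R)-9-[(TBSO)methyl]-7-(TBSO)-5-methyl-8-[(2S)-6-methylhept-5-en-2-yl]cyclonona-1,4-diene-1-carbaldehyde | `CC(C)(C)[Si](C)(C)OC[C@H]1/C(C=O)=C\C/C=C(\C)C[C@H](O[Si](C)(C)C(C)(C)C)[C@@H]1[C@@H](C)CCC=C(C)C` | intermediate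
16 | (1E,4E,7S,8R,9R)-7-hydroxy-9-(hydroxymethyl)-5-methyl-8-[(2S)-6-methylhept-5-en-2-yl]cyclonona-1,4-diene-1-carbaldehyde | `OC[C@H]1/C(C=O)=C\C/C=C(\C)C[C@H](O)[C@@H]1[C@@H](C)CCC=C(C)C` | intermediate
17 | acetic anhydride | `CC(=O)OC(C)=O` | starting material
18 | [(1R,2E,5E,8S,9R)-2-formyl-8-hydroxy-6-methyl-9-[(2S)-6-methylhept-5-en-2-yl]cyclonona-2,5-dien-1-yl]methyl acetate (hydroxyacetyldictyolal) | `CC(=O)OC[C@H]1/C(C=O)=C\C/C=C(\C)C[C@H](O)[C@@H]1[C@@H](C)CCC=C(C)C` | target

## Totals
Total steps: 11. Longest linear sequence: 11 steps (1 → 3 → 5 → 7 → 9 → 11 → 12 → 13 → 14 → 15 → 16 → 18), which is 10 steps from (S)-citronellal.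

**Three steps most likely to fail**
1. **Step 2 (enamine Michael to the alkylidene phosphonoacetate).** The acceptor is hindered, and C1 selectivity may erode with the E/Z mixture or with catalyst/substrate mismatch. Fallback: build C9–C1 by Ireland–Claisen of the (S)-citronellic ester of (Z)-HOCH2C(CO2tBu)=CHCH2OTBS (chair transition state fixes the C9/C1 relationship). Take the resulting exo-methylene acrylate through methallylation and CM, and close the ring by RCM instead of HWE.
2. **Step 7 (nine-membered-ring HWE).** Oligomerisation, or isomerisation of the β,γ-unsaturated aldehyde to the conjugated enal, is likely. Fallback: change the ring closure to an intramolecular Pd-catalysed alkenyl–alkyl (Negishi) coupling at C4–C5 on a preformed (Z)-C2=C3 enoate.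
3. **Step 5 (CM).** Poor E/Z ratio, or competing reaction of the prenyl alkene. Fallback: Brown propargylation of 5, Zr-catalysed methylalumination/I2 to the E-alkenyl iodide, then Negishi coupling with (1,3-dioxolan-2-ylmethyl)zinc bromide to give the same C3 acetal with the E-alkene fixed by syn-carbometalation.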